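**Retrosynthetic overview** (positions follow cyclopenta[c]pyridine numbering: C1, N2, C3, C4, C4a, C5, C6, C7, C7a; ring A is the N2 six-membered ring, ring B the cyclopentane)
- The target is a diester. A two-fold Mitsunobu esterification, inverting C6 in each unit, splits it into two molecules of the (6S)-amino alcohol and (2E,6E)-2,6-dimethylocta-2,6-dienedioic acid, which comes from geranyl acetate by allylic oxidation at C8 and oxidation of both termini.
- The amino alcohol goes back through ketone reduction, lactam reduction, correction of C4 by enolate protonation, C7 equilibration and cis-hydrogenation to a bicyclic enone lactam.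
- The route rests on ring B (C4a-C5-C6-C7-C7a): its oxygen sits at C6 between C5H2 and the methyl-bearing C7, and it is fused through C4a-C7a to ring A. This is the pattern of a cyclopentenone built from a vinyl group (C4a=C5), a methyl alkyne (C7≡C7a) and CO (C6).
- Key disconnection: an intramolecular Pauson–Khand reaction of an amide-tethered 1,7-enyne cuts C4a-C7a, C5-C6 and C6-C7. Ring A closes first (alkene insertion), ring B second (CO insertion and reductive elimination), both in one step.
- The enyne amide comes from (S)-2-methylbut-3-enoic acid (resolved racemate) and N-methylbut-2-yn-1-amine. The C4 (S) centre steers C4a and is inverted afterwards.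

Key step: step 4

Assumption: in step 1 the enantiomer of 1-phenylethylamine used is the one whose salt with the (S)-acid is the less soluble diastereomer.

**Route**

Step 1
Reactants: 1 (±)-2-methylbut-3-enoic acid; 2 1-phenylethylamine, whichever enantiomer crystallises with the (S)-acid
Product: 3 1-phenylethylammonium (S)-2-methylbut-3-enoate
Conditions: 2 (1.0 equiv), acetone, reflux then 4 °C; recrystallise from acetone to constant rotation
Reagents that add atoms: none
Why: Classical resolution by diastereomeric salt formation, in which the two 1-phenylethylammonium salts differ in solubility so that fractional crystallisation should enrich the salt of the (S)-acid, whose stereocentre is not touched.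

Step 2
Reactants: 3 1-phenylethylammonium (S)-2-methylbut-3-enoate
Product: 4 (S)-2-methylbut-3-enoic acid
Conditions: 1 M HCl, Et2O, 0 °C
Reagents that add atoms: none
Why: Acid–base liberation, in which the mineral acid protonates the carboxylate in the cold without epimerising C2 or moving the β,γ-double bond.

Step 3
Reactants: 4 (S)-2-methylbut-3-enoic acid; 5 N-methylbut-2-yn-1-amine
Product: 6 (S)-N-(but-2-yn-1-yl)-N,2-dimethylbut-3-enamide
Conditions: DIC, HOBt, CH2Cl2, 0 °C to rt, no amine base
Reagents that add atoms: none
Why: Carbodiimide/HOBt amide coupling run without tertiary amine, so that the active ester of the α-vinyl acid should be acylated by the secondary amine faster than it enolises, keeping the future C4 as S and the double bond out of conjugation.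

Step 4
Reactants: 6 (S)-N-(but-2-yn-1-yl)-N,2-dimethylbut-3-enamide
Product: 8 (4S,4aS)-2,4,7-trimethyl-1,2,4,4a-tetrahydro-5H-cyclopenta[c]pyridine-3,6-dione, via alkyne-Co2(CO)6 complex 7 (not isolated)
Conditions: Co2(CO)8 (1.1 equiv), ClCH2CH2Cl, rt; then n-BuSMe (4 equiv), 83 °C
Reagents that add atoms: octacarbonyldicobalt Co2(CO)8, O=C=[Co](=C=O)(=C=O)(=C=O)[Co](=C=O)(=C=O)(=C=O)=C=O (one CO becomes C6 and its oxygen)
Why: Intramolecular Pauson–Khand reaction, the closest known type being the Co2(CO)8-mediated cyclocarbonylation of heteroatom-tethered 1,7-enynes: the alkyne is bound as the Co2(CO)6 complex 7, a CO ligand is lost with help from the sulfide, the vinyl group coordinates and inserts into the cobalt–C7a bond, CO inserts and reductive elimination releases the enone. Ring A (the six-membered lactam) closes in the alkene insertion by forming C4a-C7a, an exo closure with respect to both the alkene and the alkyne; ring B (the cyclopentenone) closes by CO insertion and reductive elimination, which form C5-C6 and C6-C7 as the [2+2+1] event. The one new stereocentre, C4a, is set by the resident C4 centre: in the chair-like insertion transition state the C4 methyl lies pseudo-equatorial and anti to the forming C4a-C7a bond, so the bulky dicobalt unit should add to the vinyl face remote from the methyl, leaving H4a trans to H4 (4S,4aS; C4a as in the target, C4 deliberately epimeric). The step needs this diastereofacial selectivity at the vinyl group and C4 provides it; regiochemistry needs no control because the tether forces C7a onto the internal alkene carbon and leaves the methyl-bearing alkyne carbon and the terminal CH2 to flank the new carbonyl C6. Amide rotation is fast at the reaction temperature, so the rotamer with the butynyl group near the vinyl group is available, and the neutral promoter avoids base that could conjugate the β,γ-double bond or epimerise C4.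

Step 5
Reactants: 8 (4S,4aS)-2,4,7-trimethyl-1,2,4,4a-tetrahydro-5H-cyclopenta[c]pyridine-3,6-dione
Product: 9 (4S,4aR,7R,7aR)-2,4,7-trimethylhexahydro-1H-cyclopenta[c]pyridine-3,6-dione (H4a, H7a and H7 all cis; C7 methyl on the concave face)
Conditions: H2 (4 atm), 10% Pd/C, EtOAc, rt
Reagents that add atoms: none
Why: Heterogeneous catalytic hydrogenation adds both hydrogens syn to the C7=C7a bond from the face carrying H4a, the convex face of the bent bicycle, which should set C7a (cis ring fusion) and, for now, C7 with its methyl on the concave face.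

Step 6
Reactants: 9 (4S,4aR,7R,7aR)-2,4,7-trimethylhexahydro-1H-cyclopenta[c]pyridine-3,6-dione
Product: 10 (4S,4aR,7S,7aR)-2,4,7-trimethylhexahydro-1H-cyclopenta[c]pyridine-3,6-dione (C7 methyl on the convex face, trans to C1)
Conditions: K2CO3, MeOH, rt
Reagents that add atoms: none
Why: Base-mediated epimerisation through the C6 ketone enolate is under thermodynamic control and should move the C7 methyl to the convex face, trans to C1, while the far less acidic lactam α-position C4 and the non-enolisable C4a and C7a stay as they are.

Step 7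
Reactants: 10 (4S,4aR,7S,7aR)-2,4,7-trimethylhexahydro-1H-cyclopenta[c]pyridine-3,6-dione
Product: 11 (4'S,4a'R,7'S,7a'R)-2',4',7'-trimethylhexahydrospiro[1,3-dioxolane-2,6'-cyclopenta[c]pyridin]-3'(2'H)-one
Conditions: HOCH2CH2OH, TsOH·H2O (cat.), toluene, reflux, Dean–Stark
Reagents that add atoms: ethylene glycol, OCCO
Why: Acid-catalysed ketalisation with azeotropic removal of water masks the C6 ketone as a 1,3-dioxolane that is inert to amide bases and LiAlH4, and acid cannot erode C7 because it already has its thermodynamic configuration.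

Step 8
Reactants: 11 (4'S,4a'R,7'S,7a'R)-2',4',7'-trimethylhexahydrospiro[1,3-dioxolane-2,6'-cyclopenta[c]pyridin]-3'(2'H)-one
Product: 13 (4'R,4a'R,7'S,7a'R)-2',4',7'-trimethylhexahydrospiro[1,3-dioxolane-2,6'-cyclopenta[c]pyridin]-3'(2'H)-one, via lithium enolate 12 (not isolated)
Conditions: LiN(i-Pr)2 (1.5 equiv), THF, −78 to 0 °C; then AcOH in THF, −78 °C
Reagents that add atoms: none
Why: Kinetic protonation of a lactam enolate: enolisation erases C4, and the proton should return from the convex face (the face of H4a and H7a) because the concave face of C4 is screened by ring B, whose C4a-C5 bond stands pseudo-axial to avoid allylic strain with the C4 methyl, giving H4 cis to H4a as in the target.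

Step 9
Reactants: 13 (4'R,4a'R,7'S,7a'R)-2',4',7'-trimethylhexahydrospiro[1,3-dioxolane-2,6'-cyclopenta[c]pyridin]-3'(2'H)-one
Product: 14 (4'R,4a'S,7'S,7a'R)-2',4',7'-trimethyloctahydrospiro[1,3-dioxolane-2,6'-cyclopenta[c]pyridine]
Conditions: LiAlH4, THF, reflux; Fieser work-up
Reagents that add atoms: none
Why: LiAlH4 reduction of a tertiary lactam to the cyclic tertiary amine through the iminium ion, with the dioxolane and all four stereocentres inert.

Step 10
Reactants: 14 (4'R,4a'S,7'S,7a'R)-2',4',7'-trimethyloctahydrospiro[1,3-dioxolane-2,6'-cyclopenta[c]pyridine]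
Product: 15 (4R,4aS,7S,7aR)-2,4,7-trimethyloctahydro-6H-cyclopenta[c]pyridin-6-one
Conditions: 2 M HCl, THF, rt; then aq. NaOH
Reagents that add atoms: water, O
Why: Aqueous acid hydrolysis of the dioxolane, in which the protonated amine is stable and C7 cannot drift because it already sits in its thermodynamic configuration.

Step 11
Reactants: 15 (4R,4aS,7S,7aR)-2,4,7-trimethyloctahydro-6H-cyclopenta[c]pyridin-6-one
Product: 16 (4R,4aS,6S,7S,7aR)-2,4,7-trimethyloctahydro-1H-cyclopenta[c]pyridin-6-ol (hydroxyl on the concave face, trans to the C7 methyl)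
Conditions: NaBH4, MeOH, −20 °C
Reagents that add atoms: none
Why: Borohydride reduction of a cyclopentanone, in which the small hydride should attack C6 from the convex face because the concave face is blocked by cis-fused ring A, placing the hydroxyl on the concave face (6S).

Step 12
Reactants: 17 geranyl acetate
Product: 18 (2E,6E)-8-hydroxy-3,7-dimethylocta-2,6-dien-1-yl acetate
Conditions: SeO2 (cat.), t-BuOOH, CH2Cl2, rt
Reagents that add atoms: selenium dioxide SeO2, O=[Se]=O (catalytic oxygen carrier); tert-butyl hydroperoxide, CC(C)(C)OO (terminal oxidant)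
Why: Sharpless SeO2/t-BuOOH allylic oxidation (ene reaction then [2,3]-sigmatropic shift) is selective for the (E)-methyl of the terminal trisubstituted alkene, which fixes the 6E geometry, while the alkene next to the acetate is deactivated.

Step 13
Reactants: 18 (2E,6E)-8-hydroxy-3,7-dimethylocta-2,6-dien-1-yl acetate
Product: 19 (2E,6E)-2,6-dimethylocta-2,6-diene-1,8-diol
Conditions: K2CO3 (cat.), MeOH, rt
Reagents that add atoms: none
Why: Base-catalysed transesterification with methanol removes the acetate without touching either alkene.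

Step 14
Reactants: 19 (2E,6E)-2,6-dimethylocta-2,6-diene-1,8-diol
Product: 20 (2E,6E)-2,6-dimethylocta-2,6-dienedial
Conditions: MnO2 (excess), CH2Cl2, rt
Reagents that add atoms: none
Why: MnO2 oxidation is specific for allylic alcohols, stops at the aldehyde and keeps both E double bonds.

Step 15
Reactants: 20 (2E,6E)-2,6-dimethylocta-2,6-dienedial
Product: 21 (2E,6E)-2,6-dimethylocta-2,6-dienedioic acid
Conditions: NaClO2, NaH2PO4, 2-methylbut-2-ene, t-BuOH/H2O, 0 °C to rt
Reagents that add atoms: sodium chlorite NaClO2, [Na+].[O-]Cl=O
Why: Pinnick oxidation takes enals to enoic acids without double-bond isomerisation, the alkene scavenger removing the hypochlorous acid formed.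

Step 16
Reactants: 16 (4R,4aS,6S,7S,7aR)-2,4,7-trimethyloctahydro-1H-cyclopenta[c]pyridin-6-ol (2.2 equiv); 21 (2E,6E)-2,6-dimethylocta-2,6-dienedioic acid
Product: 22 bis[(4R,4aS,6R,7S,7aR)-2,4,7-trimethyloctahydro-1H-cyclopenta[c]pyridin-6-yl] (2E,6E)-2,6-dimethylocta-2,6-dienedioate (CNP0240822.3)
Conditions: PPh3, DIAD, THF, 0 °C to rt
Reagents that add atoms: none
Why: Two-fold Mitsunobu esterification, in which each carboxylate displaces the oxyphosphonium group at C6 by SN2 from the open convex face and so inverts 6S to 6R in both units, with the tertiary amines and the enoate double bonds as spectators.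

**Compound list**
1 | (±)-2-methylbut-3-enoic acid | C=CC(C)C(O)=O | starting material
2 | 1-phenylethylamine (one enantiomer; configuration of the amine not encoded in the SMILES of 2 and 3) | CC(N)c1ccccc1 | starting material
3 | 1-phenylethylammonium (S)-2-methylbut-3-enoate | [O-]C(=O)[C@@H](C)C=C.CC([NH3+])c1ccccc1 | intermediate
4 | (S)-2-methylbut-3-enoic acid | OC(=O)[C@@H](C)C=C | intermediate
5 | N-methylbut-2-yn-1-amine | CC#CCNC | starting material
6 | (S)-N-(but-2-yn-1-yl)-N,2-dimethylbut-3-enamide | CC#CCN(C)C(=O)[C@@H](C)C=C | intermediate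
7 | hexacarbonyldicobalt complex of the alkyne of 6, drawn as the dicobaltatetrahedrane | CC12[Co]3(=C=O)(=C=O)(=C=O)[Co]1(=C=O)(=C=O)(=C=O)C23CN(C)C(=O)[C@@H](C)C=C | intermediate
8 | (4S,4aS)-2,4,7-trimethyl-1,2,4,4a-tetrahydro-5H-cyclopenta[c]pyridine-3,6-dione | O=C1C[C@@H]2C(CN(C)C(=O)[C@H]2C)=C1C | intermediate
9 | (4S,4aR,7R,7aR)-2,4,7-trimethylhexahydro-1H-cyclopenta[c]pyridine-3,6-dione | O=C1C[C@@H]2[C@@H](CN(C)C(=O)[C@H]2C)[C@H]1C | intermediate
10 | (4S,4aR,7S,7aR)-2,4,7-trimethylhexahydro-1H-cyclopenta[c]pyridine-3,6-dione | O=C1C[C@@H]2[C@@H](CN(C)C(=O)[C@H]2C)[C@@H]1C | intermediate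
11 | (4'S,4a'R,7'S,7a'R)-2',4',7'-trimethylhexahydrospiro[1,3-dioxolane-2,6'-cyclopenta[c]pyridin]-3'(2'H)-one | C13(OCCO3)C[C@@H]2[C@@H](CN(C)C(=O)[C@H]2C)[C@@H]1C | intermediate
12 | lithium enolate of 11 (C3-OLi, C3=C4) | C13(OCCO3)C[C@@H]2[C@@H](CN(C)C(O[Li])=C2C)[C@@H]1C | intermediate
13 | (4'R,4a'R,7'S,7a'R)-2',4',7'-trimethylhexahydrospiro[1,3-dioxolane-2,6'-cyclopenta[c]pyridin]-3'(2'H)-one | C13(OCCO3)C[C@@H]2[C@@H](CN(C)C(=O)[C@@H]2C)[C@@H]1C | intermediate
14 | (4'R,4a'S,7'S,7a'R)-2',4',7'-trimethyloctahydrospiro[1,3-dioxolane-2,6'-cyclopenta[c]pyridine] | C13(OCCO3)C[C@@H]2[C@@H](CN(C)C[C@@H]2C)[C@@H]1C | intermediate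
15 | (4R,4aS,7S,7aR)-2,4,7-trimethyloctahydro-6H-cyclopenta[c]pyridin-6-one | O=C1C[C@@H]2[C@@H](CN(C)C[C@@H]2C)[C@@H]1C | intermediate
16 | (4R,4aS,6S,7S,7aR)-2,4,7-trimethyloctahydro-1H-cyclopenta[c]pyridin-6-ol | O[C@H]1C[C@@H]2[C@@H](CN(C)C[C@@H]2C)[C@@H]1C | intermediate
17 | geranyl acetate | CC(C)=CCC/C(C)=C/COC(C)=O | starting material
18 | (2E,6E)-8-hydroxy-3,7-dimethylocta-2,6-dien-1-yl acetate | OC/C(C)=C/CC/C(C)=C/COC(C)=O | intermediate
19 | (2E,6E)-2,6-dimethylocta-2,6-diene-1,8-diol | OC/C(C)=C/CC/C(C)=C/CO | intermediate
20 | (2E,6E)-2,6-dimethylocta-2,6-dienedial | O=C/C(C)=C/CC/C(C)=C/C=O | intermediate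
21 | (2E,6E)-2,6-dimethylocta-2,6-dienedioic acid | OC(=O)/C(C)=C/CC/C(C)=C/C(O)=O | intermediate
22 | bis[(4R,4aS,6R,7S,7aR)-2,4,7-trimethyloctahydro-1H-cyclopenta[c]pyridin-6-yl] (2E,6E)-2,6-dimethylocta-2,6-dienedioate | C/C(=C\C(=O)O[C@@H]1C[C@@H]2[C@@H](CN(C)C[C@@H]2C)[C@@H]1C)CC/C=C(\C)C(=O)O[C@@H]1C[C@@H]2[C@@H](CN(C)C[C@@H]2C)[C@@H]1C | target

**Step count**
Total: 16 steps. Longest linear sequence: 12 steps (steps 1 to 11, then step 16); the diacid branch is steps 12 to 15.

**Steps most likely to fail**

Step 4 (Pauson–Khand). The vinyl group may insert slowly, because the 1,7-enyne reacts only from the amide rotamer that brings the two π systems together. The β,γ-double bond may migrate into conjugation at cobalt, or C4 may discriminate the vinyl faces only weakly. The fallback sets out from 6 and returns at 8. CO is replaced by an isocyanide in a [2+2+1] cyclisation on zerovalent nickel (Ni(cod)2, PBu3, 2,6-dimethylphenyl isocyanide, DMF/THF, rt). This runs at room temperature through a nickelacyclopentene and should give (4S,4aS)-6-[(2,6-dimethylphenyl)imino]-2,4,7-trimethyl-1,2,4,4a,5,6-hexahydro-3H-cyclopenta[c]pyridin-3-one F1. Hydrolysis of the imine with aqueous oxalic acid in THF then gives 8.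

Step 8 (C4 inversion). Enolisation may be incomplete, because the C4–H to be removed sits on the concave face. Facial selectivity in the proton return may also be lost if protonation occurs on oxygen and the resulting enol tautomerises later. The fallback sets out from 11 and returns at 13. It uses thermodynamic equilibration (KOt-Bu, t-BuOH, reflux) by reversible enolisation, chromatographic separation of 13 from 11, and resubmission of recovered 11; the two epimers should be close in energy because each can place the C4 methyl pseudo-equatorial. No compound outside the list is made (F0).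

Step 16 (double Mitsunobu). The second esterification may stall at the mono-ester, the activated alcohol may eliminate to the cyclopentene, or ion-pairing of the diacid with the tertiary amines may slow protonation of the betaine. The fallback sets out from 16 and returns at 22. The inversion is done first with the more acidic 4-nitrobenzoic acid (PPh3, DIAD, THF) to give (4R,4aS,6R,7S,7aR)-2,4,7-trimethyloctahydro-1H-cyclopenta[c]pyridin-6-yl 4-nitrobenzoate F2. Methanolysis (K2CO3, MeOH) gives (4R,4aS,6R,7S,7aR)-2,4,7-trimethyloctahydro-1H-cyclopenta[c]pyridin-6-ol F3. This is acylated twice with 21 with retention (EDC·HCl, DMAP, CH2Cl2, 0 °C) to give 22.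

**Further compounds**
F1 | step 4 | (4S,4aS)-6-[(2,6-dimethylphenyl)imino]-2,4,7-trimethyl-1,2,4,4a,5,6-hexahydro-3H-cyclopenta[c]pyridin-3-one | Cc1cccc(C)c1N=C1C[C@@H]2C(CN(C)C(=O)[C@H]2C)=C1C
F0 | step 8 | none | none
F2 | step 16 | (4R,4aS,6R,7S,7aR)-2,4,7-trimethyloctahydro-1H-cyclopenta[c]pyridin-6-yl 4-nitrobenzoate | O=C(O[C@@H]1C[C@@H]2[C@@H](CN(C)C[C@@H]2C)[C@@H]1C)c1ccc(cc1)[N+](=O)[O-]
F3 | step 16 | (4R,4aS,6R,7S,7aR)-2,4,7-trimethyloctahydro-1H-cyclopenta[c]pyridin-6-ol | O[C@@H]1C[C@@H]2[C@@H](CN(C)C[C@@H]2C)[C@@H]1C
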